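The 1,2-dioxane (O1, O2, C3–C6) is opened at C4–C5 and O1–C6. Both bonds are made in one flask from an acyclic 1,5-diene, a methyl 2-methyl-2-vinylpent-4-enoate that carries the epoxy-terpenoid chain on C4. Heat brings about a Cope rearrangement that joins the vinyl terminus to the methylidene CH2 (C4–C5). It also puts the alkene into conjugation with the ester and releases a new methylidene at C6. Cobalt-catalysed silylperoxidation with O2 then turns that methylidene into the C6 methyl group and the O1–C6 bond. This exploits that C6 is a methyl-bearing tertiary peroxy carbon and that C3 is the β-carbon of the propanoate, where the ring closes next.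

Key step: step 8

Remark: the dioxane is numbered O1, O2, C3 (bears the propanoic acid), C4, C5, C6. Compounds 13, 15 and 16 are used as epimer mixtures at the one centre left undrawn in their SMILES.

Step 1
Reactants: 1 dihydro-β-ionone; 2 triethyl phosphonoacetate
Product: 3 ethyl (2E)-3-methyl-5-(2,6,6-trimethylcyclohex-1-en-1-yl)pent-2-enoate
Conditions: NaH, THF, 0 °C to reflux; chromatography
Reagents that add atoms: none
Why: Horner–Wadsworth–Emmons olefination of the methyl ketone should favour the (E)-trisubstituted enoate, and the minor (Z)-isomer is removed on silica.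

Step 2
Reactants: 3 ethyl (2E)-enoate
Product: 4 (2E)-3-methyl-5-(2,6,6-trimethylcyclohex-1-en-1-yl)pent-2-en-1-ol
Conditions: DIBAL-H, CH2Cl2, −78 °C; Rochelle salt
Reagents that add atoms: none
Why: 1,2-reduction of the conjugated ester with DIBAL-H should give the allylic alcohol without touching either alkene.

Step 3
Reactants: 4 allylic alcohol
Product: 5 [(2S,3S)-3-methyl-3-[2-(2,6,6-trimethylcyclohex-1-en-1-yl)ethyl]oxiran-2-yl]methanol
Conditions: Ti(OiPr)4 (cat.), L-(+)-diethyl tartrate (cat.), t-BuOOH, 4 Å MS, CH2Cl2, −20 °C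
Reagents that add atoms: tert-butyl hydroperoxide CC(C)(C)OO
Why: Sharpless asymmetric epoxidation with the L-(+)-tartrate sets both oxirane centres as (2S,3S) on the (E)-alkene, and because it is hydroxyl-directed it leaves the tetrasubstituted ring alkene alone.

Step 4
Reactants: 5 epoxy alcohol
Product: 6 [(2S,3S)-3-methyl-3-[2-(2,6,6-trimethylcyclohex-1-en-1-yl)ethyl]oxiran-2-yl]methyl 4-methylbenzenesulfonate
Conditions: TsCl, Et3N, DMAP (cat.), CH2Cl2, 0 °C
Reagents that add atoms: 4-toluenesulfonyl chloride Cc1ccc(cc1)S(=O)(=O)Cl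
Why: O-sulfonylation of the primary alcohol under buffered conditions leaves the oxirane and its stereocentres untouched.

Step 5
Reactants: 6 epoxy tosylate; 7 2-methylprop-2-en-1-ol
Product: 9 2-methylidene-4-[(2S,3S)-3-methyl-3-[2-(2,6,6-trimethylcyclohex-1-en-1-yl)ethyl]oxiran-2-yl]butan-1-ol, via dilithiated methallyl alcohol 8 (not isolated)
Conditions: 7, n-BuLi (2.2 equiv), TMEDA, Et2O, 0 °C to rt; CuI (cat.), −78 °C; then 6, −78 to −20 °C
Reagents that add atoms: none
Why: copper-catalysed SN2 alkylation at the allylic carbon terminus of the dianion should hit the primary sulfonate faster than the hindered trisubstituted oxirane.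

Step 6
Reactants: 9 allylic alcohol
Product: 10 (2S,3S)-3-[3-(bromomethyl)but-3-en-1-yl]-2-methyl-2-[2-(2,6,6-trimethylcyclohex-1-en-1-yl)ethyl]oxirane
Conditions: CBr4, PPh3, 2,6-lutidine, CH2Cl2, 0 °C
Reagents that add atoms: carbon tetrabromide BrC(Br)(Br)Br
Why: the Appel reaction turns the primary allylic alcohol into the bromide under neutral conditions that an oxirane tolerates, and SN2 and SN2′ paths give the same product on this 2-substituted allyl unit.

Step 7
Reactants: 10 allylic bromide; 11 methyl tiglate
Product: 13 methyl 2-ethenyl-2-methyl-4-methylidene-6-[(2S,3S)-3-methyl-3-[2-(2,6,6-trimethylcyclohex-1-en-1-yl)ethyl]oxiran-2-yl]hexanoate (both C2 epimers), via lithium dienolate of methyl tiglate 12 (not isolated)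
Conditions: LDA, DMPU, THF, −78 °C; then 10, −78 to −30 °C
Reagents that add atoms: none
Why: deconjugative alkylation of the extended enolate takes place at the α-carbon, and the quaternary centre it creates is lost again in step 8, so its configuration does not matter.

Step 8
Reactants: 13 1,5-diene ester
Product: 15 methyl (2E)-2,6-dimethyl-8-[(2S,3S)-3-methyl-3-[2-(2,6,6-trimethylcyclohex-1-en-1-yl)ethyl]oxiran-2-yl]-6-(triethylsilylperoxy)oct-2-enoate (both C6 epimers), via dienoate 14 (not isolated)
Conditions: o-xylene, BHT, base-washed sealed vessel, 175 °C; then 20 °C, ClCH2CH2Cl, Co(thd)2 (cat.), Et3SiH, O2 (1 atm)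
Reagents that add atoms: dioxygen O=O; triethylsilane CC[SiH](CC)CC
Why: Heating drives the chair-like [3,3]-sigmatropic Cope rearrangement of the 3,3-disubstituted 1,5-diene, made irreversible by conjugation of the new alkene with the ester; it forms C4–C5, and the ester in the pseudo-equatorial place should give the (E)-enoate 14. In the same flask the Mukaiyama–Isayama peroxidation transfers a hydrogen atom from a cobalt hydride to the freshly released methylidene, the tertiary C6 radical takes up O2 and the cobalt peroxide is silylated, which forms O1–C6 and the C6 methyl group. Both are known reaction types and only their telescoping is particular to this route. No ring closes here; the dioxane closes in step 9. C6 is the only new stereocentre and no element controls it, because O2 meets a planar acyclic radical, so both C6 epimers are carried on and parted after step 9. The step needs chemoselectivity among three C=C bonds: hydrogen atom transfer prefers the unhindered 1,1-disubstituted alkene over the electron-poor enoate and the shielded tetrasubstituted ring alkene, and the oxirane is inert to acid-free heat and to the neutral cobalt system.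

Step 9
Reactants: 15 silyl peroxide
Product: 17 methyl (2R)-2-[(3S,6R)-6-methyl-6-[2-[(2S,3S)-3-methyl-3-[2-(2,6,6-trimethylcyclohex-1-en-1-yl)ethyl]oxiran-2-yl]ethyl]-1,2-dioxan-3-yl]propanoate, via hydroperoxide 16 (not isolated)
Conditions: K2CO3 (cat.), MeOH, 0 °C; then Et2NH (cat.), CF3CH2OH, rt; chromatography
Reagents that add atoms: none
Why: methanolysis frees the tertiary hydroperoxide, which closes by a 6-exo-trig oxa-Michael addition through a chair with the propanoate arm and the long C6 chain equatorial (C3 set by C6), the enolate is protonated anti to the new C–O bond (C2 set by C3), and the isomers of the (6S) series are removed by chromatography.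

Step 10
Reactants: 17 methyl ester
Product: 18 (2R)-2-[(3S,6R)-6-methyl-6-[2-[(2S,3S)-3-methyl-3-[2-(2,6,6-trimethylcyclohex-1-en-1-yl)ethyl]oxiran-2-yl]ethyl]-1,2-dioxan-3-yl]propanoic acid (target)
Conditions: LiOH, THF/H2O, 0 °C; then 0.5 M HCl to pH 5, 0 °C
Reagents that add atoms: lithium hydroxide [Li+].[OH-]
Why: saponification at low temperature should be faster than enolisation of the ester, so that neither C2 nor the β-peroxy linkage at C3 is disturbed, and brief mild acidification spares the oxirane.

Compound list
1 | dihydro-β-ionone, 4-(2,6,6-trimethylcyclohex-1-en-1-yl)butan-2-one | CC(=O)CCC1=C(C)CCCC1(C)C | starting material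
2 | triethyl phosphonoacetate | CCOC(=O)CP(=O)(OCC)OCC | starting material
3 | ethyl (2E)-3-methyl-5-(2,6,6-trimethylcyclohex-1-en-1-yl)pent-2-enoate | CC1=C(CC/C(C)=C/C(=O)OCC)C(C)(C)CCC1 | intermediate
4 | (2E)-3-methyl-5-(2,6,6-trimethylcyclohex-1-en-1-yl)pent-2-en-1-ol | CC1=C(CC/C(C)=C/CO)C(C)(C)CCC1 | intermediate
5 | (2S,3S)-epoxy alcohol | CC1=C(CC[C@]2(C)O[C@H]2CO)C(C)(C)CCC1 | intermediate
6 | (2S,3S)-epoxy tosylate | CC1=C(CC[C@]2(C)O[C@H]2COS(=O)(=O)c2ccc(C)cc2)C(C)(C)CCC1 | intermediate
7 | 2-methylprop-2-en-1-ol (methallyl alcohol) | CC(=C)CO | starting material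
8 | dilithiated methallyl alcohol | [Li]CC(=C)CO[Li] | intermediate
9 | 2-methylidene-4-(epoxy-terpenoid)butan-1-ol | CC1=C(CC[C@]2(C)O[C@H]2CCC(=C)CO)C(C)(C)CCC1 | intermediate
10 | corresponding allylic bromide | CC1=C(CC[C@]2(C)O[C@H]2CCC(=C)CBr)C(C)(C)CCC1 | intermediate
11 | methyl tiglate, methyl (2E)-2-methylbut-2-enoate | C/C=C(\C)C(=O)OC | starting material
12 | lithium dienolate of methyl tiglate | C=CC(C)=C(OC)O[Li] | intermediate
13 | methyl 2-ethenyl-2-methyl-4-methylidenehexanoate bearing the epoxy-terpenoid group on C6 (C2 epimers) | CC1=C(CC[C@]2(C)O[C@H]2CCC(=C)CC(C)(C=C)C(=O)OC)C(C)(C)CCC1 | intermediate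
14 | methyl (2E)-2-methyl-6-methylideneoct-2-enoate bearing the epoxy-terpenoid group on C8 | CC1=C(CC[C@]2(C)O[C@H]2CCC(=C)CC/C=C(\C)C(=O)OC)C(C)(C)CCC1 | intermediate
15 | tertiary triethylsilyl peroxide of 14 (C6 epimers) | CC1=C(CC[C@]2(C)O[C@H]2CCC(C)(CC/C=C(\C)C(=O)OC)OO[Si](CC)(CC)CC)C(C)(C)CCC1 | intermediate
16 | tertiary hydroperoxide (C6 epimers) | CC1=C(CC[C@]2(C)O[C@H]2CCC(C)(CC/C=C(\C)C(=O)OC)OO)C(C)(C)CCC1 | intermediate
17 | methyl ester of the target, (2R,3S,6R) and (2S,3S)-oxirane | CC1=C(CC[C@]2(C)O[C@H]2CC[C@]2(C)CC[C@@H]([C@@H](C)C(=O)OC)OO2)C(C)(C)CCC1 | intermediate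
18 | CNP0204283.1 | CC1=C(CC[C@]2(C)O[C@H]2CC[C@]2(C)CC[C@@H]([C@@H](C)C(=O)O)OO2)C(C)(C)CCC1 | target

Total step count: 10. Longest linear sequence: 10 (1 to 18).

Steps most likely to fail

Step 8. The long thermal stage may isomerise the oxirane or stall before the peroxidation, and residual 13 would then be peroxidised at the wrong connectivity. The fallback sets out from 9 and comes back at 15. It replaces the Cope route by an oxygen-based [3,3] shift at lower temperature.
- Alcohol 9 is vinylated with butyl vinyl ether under Pd(II)/phenanthroline catalysis to the allyl vinyl ether F1.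
- F1 undergoes Claisen rearrangement at about 120 °C to the γ,δ-unsaturated aldehyde F2.
- A Wittig reaction with methyl 2-(triphenylphosphoranylidene)propanoate gives 14, which is now isolated and purified.
- 14 is then submitted alone to Co(thd)2, Et3SiH and O2 to give 15.

Step 9. Poor discrimination between the two chairs, slow closure onto the α-methyl enoate and attack of the peroxide anion on the oxirane may erode the outcome. The main products of the (6R) and (6S) series may also be hard to part, because both are trans-rings. The fallback sets out from 10 and comes back at 18. It puts the facial choice at C3 under auxiliary control, so that the C6 epimers become cis and trans ring isomers.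
- (S)-4-benzyloxazolidin-2-one is acylated with tigloyl chloride to the imide F3.
- The sodium dienolate of F3 is alkylated with 10 to the α-allylated imide F4.
- Heating gives the enoyl imide F5, and cobalt peroxidation gives the silyl peroxide F6.
- Buffered TBAF frees the hydroperoxide F7, which closes with Et2NH to the dioxane imide F8. F8 is purified on silica.
- LiOH/H2O2 releases 18.
- If the sense of induction is the opposite one, the (R)-auxiliary is used.

Step 5. The strongly basic allyllithium may open or isomerise the oxirane instead of displacing the sulfonate. The fallback sets out from 5 and comes back at 9. It forms the same C–C framework by cross-coupling.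
- Parikh–Doering oxidation of 5 gives the epoxy aldehyde F9.
- Methylenation with Ph3P=CH2 gives the vinyl oxirane F10.
- 9-BBN adds to the terminal alkene only and gives the alkylborane F11.
- A B-alkyl Suzuki coupling of F11 with 2-bromoprop-2-en-1-ol (PdCl2(dppf), K3PO4) gives 9.

Further compounds
F1 | step 8 | allyl vinyl ether of 9 | CC1=C(CC[C@]2(C)O[C@H]2CCC(=C)COC=C)C(C)(C)CCC1
F2 | step 8 | 4-methylidene-6-(epoxy-terpenoid)hexanal | CC1=C(CC[C@]2(C)O[C@H]2CCC(=C)CCC=O)C(C)(C)CCC1
F3 | step 9 | (S)-4-benzyl-3-[(2E)-2-methylbut-2-enoyl]oxazolidin-2-one | C/C=C(\C)C(=O)N1[C@@H](Cc2ccccc2)COC1=O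
F4 | step 9 | α-allylated α-vinyl imide | CC1=C(CC[C@]2(C)O[C@H]2CCC(=C)CC(C)(C=C)C(=O)N2[C@@H](Cc3ccccc3)COC2=O)C(C)(C)CCC1
F5 | step 9 | (E)-enoyl imide after Cope rearrangement | CC1=C(CC[C@]2(C)O[C@H]2CCC(=C)CC/C=C(\C)C(=O)N2[C@@H](Cc3ccccc3)COC2=O)C(C)(C)CCC1
F6 | step 9 | triethylsilyl peroxide of F5 | CC1=C(CC[C@]2(C)O[C@H]2CCC(C)(CC/C=C(\C)C(=O)N2[C@@H](Cc3ccccc3)COC2=O)OO[Si](CC)(CC)CC)C(C)(C)CCC1
F7 | step 9 | hydroperoxy enoyl imide | CC1=C(CC[C@]2(C)O[C@H]2CCC(C)(CC/C=C(\C)C(=O)N2[C@@H](Cc3ccccc3)COC2=O)OO)C(C)(C)CCC1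
F8 | step 9 | dioxane imide, (2R,3S,6R) | CC1=C(CC[C@]2(C)O[C@H]2CC[C@]2(C)CC[C@@H]([C@@H](C)C(=O)N3[C@@H](Cc4ccccc4)COC3=O)OO2)C(C)(C)CCC1
F9 | step 5 | epoxy aldehyde from 5 | CC1=C(CC[C@]2(C)O[C@H]2C=O)C(C)(C)CCC1
F10 | step 5 | vinyl oxirane | CC1=C(CC[C@]2(C)O[C@H]2C=C)C(C)(C)CCC1
F11 | step 5 | B-alkyl-9-borabicyclo[3.3.1]nonane | CC1=C(CC[C@]2(C)O[C@H]2CCB2C3CCCC2CCC3)C(C)(C)CCC1
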